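The route rests on disconnecting ring C at O1–C8a and C4–C4a, which turns ring A into an aryne across C4a and C8a. One operation inserts this aryne into the carboxyl C–O bond of 3-phenylpropiolic acid, so that C8a receives the oxygen and C4a the alkynyl ketone. The step exploits the adjacent oxygen and acyl carbon on C8a and C4a, flanked by the C5 oxygen and the C8 side chain. The precursor is an ortho-silyl aryl triflate (silicon on C4a, triflate on C8a) with benzyl ethers at C5 and C7 and the (R)-configured C8 side chain, its ketone masked as a dioxolane. Ring closure, C3 hydroxylation and deprotection finish the flavonol.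

Key step: step 14

Remark: O1 and C2–C8a are flavone positions, used also for open precursors. The heptane chain is numbered from the guaiacyl end, so the stereocentre is C3 and the ketone carbon is C5. ArG = 4-(benzyloxy)-3-methoxyphenyl; K = (2R)-4-ArG-1-[2-(2-phenylethyl)-1,3-dioxolan-2-yl]butan-2-yl (the ketal-protected side chain).

Step 1
Reactants: 1 3-(4-hydroxy-3-methoxyphenyl)propan-1-ol
Product: 2 3-[4-(benzyloxy)-3-methoxyphenyl]propan-1-ol
Conditions: BnBr, K2CO3, acetone, reflux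
Reagents that add atoms: benzyl bromide BrCc1ccccc1
Why: Williamson ether synthesis, in which carbonate ionises only the phenol and the phenoxide displaces bromide while the primary alcohol stays free.

Step 2
Reactants: 2 3-[4-(benzyloxy)-3-methoxyphenyl]propan-1-ol
Product: 3 3-[4-(benzyloxy)-3-methoxyphenyl]propanal
Conditions: TEMPO (cat.), PhI(OAc)2, CH2Cl2, rt
Reagents that add atoms: none
Why: TEMPO-catalysed oxoammonium oxidation should stop at the aldehyde and spare the electron-rich ring.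

Step 3
Reactants: 3 3-[4-(benzyloxy)-3-methoxyphenyl]propanal; 4 dimethyl (2-oxo-4-phenylbutyl)phosphonate
Product: 5 (E)-7-[4-(benzyloxy)-3-methoxyphenyl]-1-phenylhept-4-en-3-one
Conditions: Ba(OH)2·8H2O, THF/H2O (40:1), rt
Reagents that add atoms: none
Why: Horner–Wadsworth–Emmons olefination of the stabilised β-ketophosphonate anion should give the (E)-enone under mild hydroxide conditions.

Step 4
Reactants: 5 (E)-7-[4-(benzyloxy)-3-methoxyphenyl]-1-phenylhept-4-en-3-one
Product: 6 (3R,4E)-7-[4-(benzyloxy)-3-methoxyphenyl]-1-phenylhept-4-en-3-ol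
Conditions: (S)-2-methyl-CBS-oxazaborolidine (20 mol%), catecholborane, toluene, −78 °C
Reagents that add atoms: none
Why: Corey–Bakshi–Shibata reduction, in which the ketone binds the (S)-oxazaborolidine with the alkenyl arm as the large group, so that 1,2-hydride delivery to one carbonyl face should set C3 as (R).

Step 5
Reactants: 6 (3R,4E)-7-[4-(benzyloxy)-3-methoxyphenyl]-1-phenylhept-4-en-3-ol; 7 3,5-bis(benzyloxy)phenol
Product: 8 1,3-bis(benzyloxy)-5-{[(3S,4E)-7-ArG-1-phenylhept-4-en-3-yl]oxy}benzene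
Conditions: PPh3, DIAD, toluene, 0 °C → rt
Reagents that add atoms: none
Why: Mitsunobu etherification, in which the phenol displaces the oxyphosphonium group in an SN2 sense and inverts C3 to (S), with toluene chosen to suppress ionisation and allylic transposition.

Step 6
Reactants: 8 1,3-bis(benzyloxy)-5-{[(3S,4E)-7-ArG-1-phenylhept-4-en-3-yl]oxy}benzene
Product: 9 3,5-bis(benzyloxy)-2-[(3R,4E)-1-ArG-7-phenylhept-4-en-3-yl]phenol
Conditions: PhNEt2, 170 °C, sealed tube
Reagents that add atoms: none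
Why: Aromatic Claisen rearrangement, in which the [3,3] shift through a chair transition state with the 2-phenylethyl group equatorial forms the aryl–carbon bond suprafacially, so the (S) C–O centre should be transferred into the (R) benzylic centre with an (E)-alkene before tautomerisation to the phenol, the two ortho positions being equivalent.

Step 7
Reactants: 9 3,5-bis(benzyloxy)-2-[(3R,4E)-1-ArG-7-phenylhept-4-en-3-yl]phenol
Product: 10 3,5-bis(benzyloxy)-2-[(3R,4E)-1-ArG-7-phenylhept-4-en-3-yl]phenyl N,N-diethylcarbamate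
Conditions: ClC(O)NEt2, K2CO3, MeCN, reflux
Reagents that add atoms: N,N-diethylcarbamoyl chloride CCN(CC)C(Cl)=O
Why: O-Carbamoylation of the phenoxide gives a robust carbamate that keeps the phenol from adding to the later side-chain ketone and will direct the metalation in step 11.

Step 8
Reactants: 10 3,5-bis(benzyloxy)-2-[(3R,4E)-1-ArG-7-phenylhept-4-en-3-yl]phenyl N,N-diethylcarbamate
Product: 12 3,5-bis(benzyloxy)-2-[(3R)-1-ArG-5-hydroxy-7-phenylheptan-3-yl]phenyl N,N-diethylcarbamate (both C5 epimers), via B-alkyl-9-BBN adduct 11 (not isolated)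
Conditions: 9-BBN, THF, 65 °C; then NaOH, H2O2, THF/H2O, 0 °C → rt
Reagents that add atoms: hydrogen peroxide OO
Why: Hydroboration–oxidation, in which the bulky 9-BBN should place boron on C5, the alkene carbon remote from the branched benzylic C3, and oxidation with retention gives the C5 alcohol, whose uncontrolled carbinol centre is erased in step 9 while C3 is untouched.

Step 9
Reactants: 12 3,5-bis(benzyloxy)-2-[(3R)-1-ArG-5-hydroxy-7-phenylheptan-3-yl]phenyl N,N-diethylcarbamate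
Product: 13 3,5-bis(benzyloxy)-2-[(3R)-1-ArG-5-oxo-7-phenylheptan-3-yl]phenyl N,N-diethylcarbamate
Conditions: Dess–Martin periodinane, CH2Cl2, rt
Reagents that add atoms: none
Why: Dess–Martin oxidation of the secondary alcohol should converge both epimers on the ketone under neutral conditions.

Step 10
Reactants: 13 3,5-bis(benzyloxy)-2-[(3R)-1-ArG-5-oxo-7-phenylheptan-3-yl]phenyl N,N-diethylcarbamate
Product: 14 3,5-bis(benzyloxy)-2-K-phenyl N,N-diethylcarbamate
Conditions: (TMSOCH2)2, TMSOTf (cat.), CH2Cl2, −78 → −20 °C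
Reagents that add atoms: 1,2-bis(trimethylsilyloxy)ethane C[Si](C)(C)OCCO[Si](C)(C)C
Why: Ketalisation under aprotic silyl triflate catalysis (oxocarbenium formation and capture by the silylated diol) should mask the ketone without exposing the electron-rich β-aryl ketone to hot protic acid.

Step 11
Reactants: 14 3,5-bis(benzyloxy)-2-K-phenyl N,N-diethylcarbamate
Product: 16 3,5-bis(benzyloxy)-2-K-6-(trimethylsilyl)phenyl N,N-diethylcarbamate, via aryllithium 15 (not isolated)
Conditions: s-BuLi, TMEDA, THF, −78 °C; then TMSCl, −78 °C → rt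
Reagents that add atoms: chlorotrimethylsilane C[Si](C)(C)Cl
Why: Directed ortho-metalation, in which the carbamate, assisted by the neighbouring C5 benzyloxy group, should direct the base to the only free ortho position (the future C4a), and silylation at −78 °C precedes any anionic Fries shift.

Step 12
Reactants: 16 3,5-bis(benzyloxy)-2-K-6-(trimethylsilyl)phenyl N,N-diethylcarbamate
Product: 17 3,5-bis(benzyloxy)-2-K-6-(trimethylsilyl)phenol
Conditions: LiAlH4, THF, 0 → 65 °C; aq. NaOH work-up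
Reagents that add atoms: none
Why: Hydride reduction of the aryl carbamate (addition–elimination at the carbonyl, releasing the phenoxide) should free the phenol while ketal, aryl–silicon bond and benzyl ethers stay inert.

Step 13
Reactants: 17 3,5-bis(benzyloxy)-2-K-6-(trimethylsilyl)phenol
Product: 18 3,5-bis(benzyloxy)-2-K-6-(trimethylsilyl)phenyl trifluoromethanesulfonate
Conditions: Tf2O, pyridine, CH2Cl2, −20 → 0 °C
Reagents that add atoms: trifluoromethanesulfonic anhydride O=S(=O)(OS(=O)(=O)C(F)(F)F)C(F)(F)F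
Why: O-Sulfonylation, in which the small and highly electrophilic anhydride should triflate the doubly flanked phenol while pyridine buffers the medium for the ketal and the aryl silane.

Step 14
Reactants: 18 3,5-bis(benzyloxy)-2-K-6-(trimethylsilyl)phenyl trifluoromethanesulfonate; 19 3-phenylpropiolic acid
Product: 21 1-[4,6-bis(benzyloxy)-2-hydroxy-3-K-phenyl]-3-phenylprop-2-yn-1-one, via aryne 20 (not isolated)
Conditions: 19 (1.5 equiv), CsF (4 equiv), THF, 110 °C, sealed tube
Reagents that add atoms: none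
Why: Fluoride attacks silicon and the C4a carbanion expels triflate from C8a to give aryne 20; the carboxylate oxygen of 19 adds to C8a, the C4a aryl anion attacks the adjacent ester carbonyl to form a four-membered benzoxetene alkoxide, and its opening leaves the C8a phenoxide and the C4a ynone, forming the C8a–O and C4a–C4 bonds. The closest known reaction type is the insertion of arynes into the C–O bond of carboxylic acids to give ortho-hydroxyaryl ketones. No ring is closed and no stereocentre is formed; C3 of the side chain is remote from all bond changes and cannot epimerise. The selectivity needed is oxygen attack at C8a and not at C4a, and the C5 benzyloxy group secures it by polarising the aryne so that the nucleophile adds at the distal carbon and charge builds up next to oxygen, the small carboxylate tolerating the C8 branch. High temperature favours intramolecular acyl transfer over protonation of the aryl anion, and the reaction is stopped once 18 is consumed; any phenoxide that has already closed onto the ynone gives flavone 22, the product of step 15.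

Step 15
Reactants: 21 1-[4,6-bis(benzyloxy)-2-hydroxy-3-K-phenyl]-3-phenylprop-2-yn-1-one
Product: 22 5,7-bis(benzyloxy)-8-K-2-phenyl-4H-chromen-4-one
Conditions: K2CO3, acetone, reflux
Reagents that add atoms: none
Why: Intramolecular oxa-Michael addition of the C8a phenoxide to the ynone β-carbon in the 6-endo-dig mode, for which carbonate in aprotic acetone is the established way to favour the chromen-4-one over the 5-exo aurone.

Step 16
Reactants: 22 5,7-bis(benzyloxy)-8-K-2-phenyl-4H-chromen-4-one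
Product: 25 5,7-bis(benzyloxy)-3-hydroxy-8-[(3R)-1-ArG-5-oxo-7-phenylheptan-3-yl]-2-phenyl-4H-chromen-4-one, via flavone epoxide 23 (not isolated), via flavonol ketal 24 (not isolated)
Conditions: DMDO, acetone/CH2Cl2, 0 °C → rt; then p-TsOH·H2O (cat.), acetone/H2O, rt
Reagents that add atoms: dimethyldioxirane CC1(C)OO1; water O
Why: Epoxidation of the C2=C3 bond by the dioxirane, acid-catalysed opening of the 2,3-epoxide to the 3-hydroxyflavone and acetal hydrolysis of the dioxolane in the same aqueous acidic acetone, with the C7 benzyl ether still blocking hemiketal formation by the freed ketone.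

Step 17
Reactants: 25 5,7-bis(benzyloxy)-3-hydroxy-8-[(3R)-1-ArG-5-oxo-7-phenylheptan-3-yl]-2-phenyl-4H-chromen-4-one
Product: 26 3,5,7-trihydroxy-8-[(3R)-1-(4-hydroxy-3-methoxyphenyl)-5-oxo-7-phenylheptan-3-yl]-2-phenyl-4H-chromen-4-one
Conditions: H2 (1 atm), 10% Pd/C, EtOAc/MeOH, rt
Reagents that add atoms: none
Why: Catalytic hydrogenolysis should cleave the three benzyl ethers under neutral conditions that leave the chromenone C2=C3 bond, the dialkyl ketone and the C3 stereocentre untouched.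

Compound list
1 | 3-(4-hydroxy-3-methoxyphenyl)propan-1-ol | COc1cc(CCCO)ccc1O | starting material
2 | 3-[4-(benzyloxy)-3-methoxyphenyl]propan-1-ol | COc1cc(CCCO)ccc1OCc1ccccc1 | intermediate
3 | 3-[4-(benzyloxy)-3-methoxyphenyl]propanal | COc1cc(CCC=O)ccc1OCc1ccccc1 | intermediate
4 | dimethyl (2-oxo-4-phenylbutyl)phosphonate | COP(=O)(CC(=O)CCc1ccccc1)OC | starting material
5 | (E)-7-[4-(benzyloxy)-3-methoxyphenyl]-1-phenylhept-4-en-3-one | O=C(CCc1ccccc1)/C=C/CCc1ccc(OCc2ccccc2)c(OC)c1 | intermediate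
6 | (3R,4E)-7-[4-(benzyloxy)-3-methoxyphenyl]-1-phenylhept-4-en-3-ol | O[C@H](CCc1ccccc1)/C=C/CCc1ccc(OCc2ccccc2)c(OC)c1 | intermediate
7 | 3,5-bis(benzyloxy)phenol | Oc1cc(OCc2ccccc2)cc(OCc2ccccc2)c1 | starting material
8 | 1,3-bis(benzyloxy)-5-{[(3S,4E)-7-(4-(benzyloxy)-3-methoxyphenyl)-1-phenylhept-4-en-3-yl]oxy}benzene | c1ccccc1COc1cc(OCc2ccccc2)cc(O[C@@H](CCc2ccccc2)/C=C/CCc2ccc(OCc3ccccc3)c(OC)c2)c1 | intermediate
9 | 3,5-bis(benzyloxy)-2-[(3R,4E)-1-(4-(benzyloxy)-3-methoxyphenyl)-7-phenylhept-4-en-3-yl]phenol | Oc1cc(OCc2ccccc2)cc(OCc2ccccc2)c1[C@H](CCc1ccc(OCc2ccccc2)c(OC)c1)/C=C/CCc1ccccc1 | intermediate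
10 | 3,5-bis(benzyloxy)-2-[(3R,4E)-1-(4-(benzyloxy)-3-methoxyphenyl)-7-phenylhept-4-en-3-yl]phenyl N,N-diethylcarbamate | CCN(CC)C(=O)Oc1cc(OCc2ccccc2)cc(OCc2ccccc2)c1[C@H](CCc1ccc(OCc2ccccc2)c(OC)c1)/C=C/CCc1ccccc1 | intermediate
11 | B-alkyl-9-BBN adduct of 10, boron on C5 (not isolated; C5 epimers) | CCN(CC)C(=O)Oc1cc(OCc2ccccc2)cc(OCc2ccccc2)c1[C@H](CCc1ccc(OCc2ccccc2)c(OC)c1)CC(B1C2CCCC1CCC2)CCc1ccccc1 | intermediate
12 | 3,5-bis(benzyloxy)-2-[(3R)-1-(4-(benzyloxy)-3-methoxyphenyl)-5-hydroxy-7-phenylheptan-3-yl]phenyl N,N-diethylcarbamate (both C5 epimers) | CCN(CC)C(=O)Oc1cc(OCc2ccccc2)cc(OCc2ccccc2)c1[C@H](CCc1ccc(OCc2ccccc2)c(OC)c1)CC(O)CCc1ccccc1 | intermediate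
13 | 3,5-bis(benzyloxy)-2-[(3R)-1-(4-(benzyloxy)-3-methoxyphenyl)-5-oxo-7-phenylheptan-3-yl]phenyl N,N-diethylcarbamate | CCN(CC)C(=O)Oc1cc(OCc2ccccc2)cc(OCc2ccccc2)c1[C@H](CCc1ccc(OCc2ccccc2)c(OC)c1)CC(=O)CCc1ccccc1 | intermediate
14 | 3,5-bis(benzyloxy)-2-{(2R)-4-[4-(benzyloxy)-3-methoxyphenyl]-1-[2-(2-phenylethyl)-1,3-dioxolan-2-yl]butan-2-yl}phenyl N,N-diethylcarbamate | CCN(CC)C(=O)Oc1cc(OCc2ccccc2)cc(OCc2ccccc2)c1[C@H](CCc1ccc(OCc2ccccc2)c(OC)c1)CC1(CCc2ccccc2)OCCO1 | intermediate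
15 | 6-lithio derivative of 14 (not isolated) | CCN(CC)C(=O)Oc1c([Li])c(OCc2ccccc2)cc(OCc2ccccc2)c1[C@H](CCc1ccc(OCc2ccccc2)c(OC)c1)CC1(CCc2ccccc2)OCCO1 | intermediate
16 | 3,5-bis(benzyloxy)-2-{(2R)-4-[4-(benzyloxy)-3-methoxyphenyl]-1-[2-(2-phenylethyl)-1,3-dioxolan-2-yl]butan-2-yl}-6-(trimethylsilyl)phenyl N,N-diethylcarbamate | CCN(CC)C(=O)Oc1c([Si](C)(C)C)c(OCc2ccccc2)cc(OCc2ccccc2)c1[C@H](CCc1ccc(OCc2ccccc2)c(OC)c1)CC1(CCc2ccccc2)OCCO1 | intermediate
17 | 3,5-bis(benzyloxy)-2-{(2R)-4-[4-(benzyloxy)-3-methoxyphenyl]-1-[2-(2-phenylethyl)-1,3-dioxolan-2-yl]butan-2-yl}-6-(trimethylsilyl)phenol | Oc1c([Si](C)(C)C)c(OCc2ccccc2)cc(OCc2ccccc2)c1[C@H](CCc1ccc(OCc2ccccc2)c(OC)c1)CC1(CCc2ccccc2)OCCO1 | intermediate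
18 | 3,5-bis(benzyloxy)-2-{(2R)-4-[4-(benzyloxy)-3-methoxyphenyl]-1-[2-(2-phenylethyl)-1,3-dioxolan-2-yl]butan-2-yl}-6-(trimethylsilyl)phenyl trifluoromethanesulfonate | C[Si](C)(C)c1c(OCc2ccccc2)cc(OCc2ccccc2)c([C@H](CCc2ccc(OCc3ccccc3)c(OC)c2)CC2(CCc3ccccc3)OCCO2)c1OS(=O)(=O)C(F)(F)F | intermediate
19 | 3-phenylpropiolic acid | OC(=O)C#Cc1ccccc1 | starting material
20 | 3,5-bis(benzyloxy)-6-{(2R)-4-[4-(benzyloxy)-3-methoxyphenyl]-1-[2-(2-phenylethyl)-1,3-dioxolan-2-yl]butan-2-yl}-1,2-didehydrobenzene (aryne across C4a and C8a; not isolated) | C1#CC(OCc2ccccc2)=CC(OCc2ccccc2)=C1[C@H](CCc1ccc(OCc2ccccc2)c(OC)c1)CC1(CCc2ccccc2)OCCO1 | intermediate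
21 | 1-{4,6-bis(benzyloxy)-2-hydroxy-3-[(2R)-4-(4-(benzyloxy)-3-methoxyphenyl)-1-(2-(2-phenylethyl)-1,3-dioxolan-2-yl)butan-2-yl]phenyl}-3-phenylprop-2-yn-1-one | O=C(C#Cc1ccccc1)c1c(O)c([C@H](CCc2ccc(OCc3ccccc3)c(OC)c2)CC2(CCc3ccccc3)OCCO2)c(OCc2ccccc2)cc1OCc1ccccc1 | intermediate
22 | 5,7-bis(benzyloxy)-8-{(2R)-4-[4-(benzyloxy)-3-methoxyphenyl]-1-[2-(2-phenylethyl)-1,3-dioxolan-2-yl]butan-2-yl}-2-phenyl-4H-chromen-4-one | O=c1cc(-c2ccccc2)oc2c([C@H](CCc3ccc(OCc4ccccc4)c(OC)c3)CC3(CCc4ccccc4)OCCO3)c(OCc3ccccc3)cc(OCc3ccccc3)c12 | intermediate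
23 | 2,3-epoxide of 22 (2,3-epoxyflavanone, mixture of epoxide diastereomers; not isolated) | O=C1C2OC2(c2ccccc2)Oc2c([C@H](CCc3ccc(OCc4ccccc4)c(OC)c3)CC3(CCc4ccccc4)OCCO3)c(OCc3ccccc3)cc(OCc3ccccc3)c12 | intermediate
24 | 5,7-bis(benzyloxy)-3-hydroxy-8-{(2R)-4-[4-(benzyloxy)-3-methoxyphenyl]-1-[2-(2-phenylethyl)-1,3-dioxolan-2-yl]butan-2-yl}-2-phenyl-4H-chromen-4-one (not isolated) | O=c1c(O)c(-c2ccccc2)oc2c([C@H](CCc3ccc(OCc4ccccc4)c(OC)c3)CC3(CCc4ccccc4)OCCO3)c(OCc3ccccc3)cc(OCc3ccccc3)c12 | intermediate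
25 | 5,7-bis(benzyloxy)-3-hydroxy-8-[(3R)-1-(4-(benzyloxy)-3-methoxyphenyl)-5-oxo-7-phenylheptan-3-yl]-2-phenyl-4H-chromen-4-one | O=c1c(O)c(-c2ccccc2)oc2c([C@H](CCc3ccc(OCc4ccccc4)c(OC)c3)CC(=O)CCc3ccccc3)c(OCc3ccccc3)cc(OCc3ccccc3)c12 | intermediate
26 | 3,5,7-trihydroxy-8-[(3R)-1-(4-hydroxy-3-methoxyphenyl)-5-oxo-7-phenylheptan-3-yl]-2-phenyl-4H-chromen-4-one | COc1cc(CC[C@H](CC(=O)CCc2ccccc2)c2c(O)cc(O)c3c(=O)c(O)c(-c4ccccc4)oc23)ccc1O | target

Total step count: 17. Longest linear sequence: 17 steps (1 to 26); compounds 4, 7 and 19 are bought.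

Steps most likely to fail

Step 14. The aryne may be attacked at C4a instead of C8a because of the bulky C8 branch, or the aryl anion may be protonated before acyl transfer, which stops at the aryl ester. A dioxolane oxygen may also capture the aryne intramolecularly, the propiolate may decarboxylate at the reaction temperature, and the phenoxide may close onward without control. The fallback makes the C4a–C4 bond by carbonylation instead. It sets out from silyl phenol 17, where ipso-iododesilylation with ICl (CH2Cl2, −78 °C) should replace silicon by iodine and give 3,5-bis(benzyloxy)-2-iodo-6-K-phenol F1. Carbonylative Sonogashira coupling and annulation with phenylacetylene (CO, PdCl2(PPh3)2, Et2NH, 60–100 °C) should then pass through ynone 21 in the flask and close to flavone 22, where the route is rejoined before step 16.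

Step 11. Lithiation may be diverted to the benzylic positions of the benzyl ethers, followed by Wittig-type shifts, or the lithiated carbamate may undergo anionic Fries migration before it is silylated. The fallback brings silicon in by a retro-Brook shift and sets out from carbamate 14. LiAlH4 in THF should give 3,5-bis(benzyloxy)-2-K-phenol F2. NBS with catalytic iPr2NH in CH2Cl2 should brominate ortho to the hydroxyl and give 2-bromo-3,5-bis(benzyloxy)-6-K-phenol F3, and HMDS should give its trimethylsilyl ether F4. n-BuLi at −78 °C should effect bromine–lithium exchange to the aryllithium silyl ether F5, whose 1,3 shift of silicon from oxygen to carbon gives silyl phenol 17 after protonation, where the route is rejoined before step 13.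

Step 8. Addition of the borane to the hindered internal alkene may be too slow, or regiocontrol may be lost so that boron ends up on C4. The fallback makes the regiochemistry unambiguous through a terminal alkene and sets out from carbamate 10. Ethenolysis (ethylene, second-generation Hoveyda–Grubbs catalyst, CH2Cl2) should give 3,5-bis(benzyloxy)-2-[(3R)-5-ArG-pent-1-en-3-yl]phenyl N,N-diethylcarbamate F6. Hydroboration with 9-BBN should give the terminal B-alkyl-9-BBN adduct F7, and NaOH/H2O2 the primary alcohol 3,5-bis(benzyloxy)-2-[(3R)-5-ArG-1-hydroxypentan-3-yl]phenyl N,N-diethylcarbamate F8. Dess–Martin oxidation should give 3,5-bis(benzyloxy)-2-[(3R)-5-ArG-1-oxopentan-3-yl]phenyl N,N-diethylcarbamate F9, and addition of PhCH2CH2MgBr at −78 °C returns alcohol 12, where the route is rejoined before step 9.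

Further compounds
F1 | step 14 | 3,5-bis(benzyloxy)-2-iodo-6-{(2R)-4-[4-(benzyloxy)-3-methoxyphenyl]-1-[2-(2-phenylethyl)-1,3-dioxolan-2-yl]butan-2-yl}phenol | Oc1c(I)c(OCc2ccccc2)cc(OCc2ccccc2)c1[C@H](CCc1ccc(OCc2ccccc2)c(OC)c1)CC1(CCc2ccccc2)OCCO1
F2 | step 11 | 3,5-bis(benzyloxy)-2-{(2R)-4-[4-(benzyloxy)-3-methoxyphenyl]-1-[2-(2-phenylethyl)-1,3-dioxolan-2-yl]butan-2-yl}phenol | Oc1cc(OCc2ccccc2)cc(OCc2ccccc2)c1[C@H](CCc1ccc(OCc2ccccc2)c(OC)c1)CC1(CCc2ccccc2)OCCO1
F3 | step 11 | 2-bromo-3,5-bis(benzyloxy)-6-{(2R)-4-[4-(benzyloxy)-3-methoxyphenyl]-1-[2-(2-phenylethyl)-1,3-dioxolan-2-yl]butan-2-yl}phenol | Oc1c(Br)c(OCc2ccccc2)cc(OCc2ccccc2)c1[C@H](CCc1ccc(OCc2ccccc2)c(OC)c1)CC1(CCc2ccccc2)OCCO1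
F4 | step 11 | trimethylsilyl ether of F3 | C[Si](C)(C)Oc1c(Br)c(OCc2ccccc2)cc(OCc2ccccc2)c1[C@H](CCc1ccc(OCc2ccccc2)c(OC)c1)CC1(CCc2ccccc2)OCCO1
F5 | step 11 | aryllithium from F4 by bromine–lithium exchange | C[Si](C)(C)Oc1c([Li])c(OCc2ccccc2)cc(OCc2ccccc2)c1[C@H](CCc1ccc(OCc2ccccc2)c(OC)c1)CC1(CCc2ccccc2)OCCO1
F6 | step 8 | 3,5-bis(benzyloxy)-2-[(3R)-5-(4-(benzyloxy)-3-methoxyphenyl)pent-1-en-3-yl]phenyl N,N-diethylcarbamate | CCN(CC)C(=O)Oc1cc(OCc2ccccc2)cc(OCc2ccccc2)c1[C@H](CCc1ccc(OCc2ccccc2)c(OC)c1)C=C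
F7 | step 8 | terminal B-alkyl-9-BBN adduct of F6 (benzylic configuration unchanged) | CCN(CC)C(=O)Oc1cc(OCc2ccccc2)cc(OCc2ccccc2)c1[C@H](CCc1ccc(OCc2ccccc2)c(OC)c1)CCB1C2CCCC1CCC2
F8 | step 8 | 3,5-bis(benzyloxy)-2-[(3R)-5-(4-(benzyloxy)-3-methoxyphenyl)-1-hydroxypentan-3-yl]phenyl N,N-diethylcarbamate | CCN(CC)C(=O)Oc1cc(OCc2ccccc2)cc(OCc2ccccc2)c1[C@H](CCc1ccc(OCc2ccccc2)c(OC)c1)CCO
F9 | step 8 | 3,5-bis(benzyloxy)-2-[(3R)-5-(4-(benzyloxy)-3-methoxyphenyl)-1-oxopentan-3-yl]phenyl N,N-diethylcarbamate | CCN(CC)C(=O)Oc1cc(OCc2ccccc2)cc(OCc2ccccc2)c1[C@H](CCc1ccc(OCc2ccccc2)c(OC)c1)CC=O
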